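## Retrosynthetic overview

1. Target ⇐ C13 silyl ether ⇐ macrocyclic enone; the ten-membered carbocycle is formed last, by intramolecular Nozaki–Hiyama–Kishi closure of C1–C2 (C2 vinyl iodide onto the C1 α-acetoxy aldehyde).
2. The C2 carbon comes from Takai olefination of the C3 aldehyde; a lipase unmasks the C3 primary acetate in the presence of the C8 (secondary) and C10 (tertiary) acetates and the lactone.
3. The butenolide (second ring) ⇐ intramolecular Horner–Wadsworth–Emmons closure of a C6-O phosphonoacetate onto C7 of a C7/C8 1,2-dione (from the C7≡C8 alkyne); C8 carbinol by CBS reduction.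
4. The epoxide (first ring) ⇐ hydroxyl-directed epoxidation of the C6 carbinol, itself made by catalytic asymmetric alkynylation joining enal fragment E to alkyne fragment W (C6–C7).
5. Fragment W ⇐ methallyl alcohol by Sharpless asymmetric epoxidation (first stereocentre, C10) and acetylide opening; fragment E ⇐ prenal diethyl acetal; fragment P ⇐ benzyl phosphonoacetate and formaldehyde.

Convention: locants C1–C15 in names of advanced intermediates are the germacrane locants of the target (C1 ketone, C4–C5 epoxide, C6 lactone carbinol, C7=C11 butenolide alkene, C8 and C10 acetoxy carbons, C12 lactone carbonyl, C13 hydroxymethyl, C14/C15 methyls on C10/C4).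

## Forward route

Step 1
Reactants: 1 2-methylprop-2-en-1-ol
Product: 2 (S)-(2-methyloxiran-2-yl)methanol
Conditions: Ti(OiPr)4 (5 mol %), L-(+)-diisopropyl tartrate (6 mol %), t-BuOOH (2 eq), 4 Å MS, CH2Cl2, −20 °C
Reagents that add atoms: tert-butyl hydroperoxide, CC(C)(C)OO
Why: Sharpless asymmetric epoxidation, in which the Ti–tartrate complex delivers oxygen to one enantioface of the bound allylic alcohol and so sets the future C10 stereocentre by catalyst control.

Step 2
Reactants: 2 (S)-(2-methyloxiran-2-yl)methanol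
Product: 3 (R)-tert-butyldimethyl[(2-methyloxiran-2-yl)methoxy]silane
Conditions: TBSCl, imidazole, CH2Cl2, 0 °C
Reagents that add atoms: tert-butyldimethylsilyl chloride, CC(C)(C)[Si](C)(C)Cl
Why: Silylation of the unhindered primary alcohol; the stereocentre is untouched (the descriptor changes only through CIP priorities).

Step 3
Reactants: 3 (R)-silyl glycidyl ether; 4 lithium acetylide–ethylenediamine complex
Product: 5 (R)-1-[(tert-butyldimethylsilyl)oxy]-2-methylpent-4-yn-2-ol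
Conditions: LiC≡CH·H2NCH2CH2NH2 (3 eq), DMSO, 0 °C → rt; aq. NH4Cl
Reagents that add atoms: none
Why: SN2 epoxide opening by acetylide at the unsubstituted CH2 terminus, which leaves the quaternary stereocentre intact.

Step 4
Reactants: 5 (R)-tertiary alcohol
Product: 6 (R)-1-[(tert-butyldimethylsilyl)oxy]-2-methylpent-4-yn-2-yl acetate (fragment W)
Conditions: Ac2O, Et3N, DMAP (0.5 eq), CH2Cl2, rt → 40 °C
Reagents that add atoms: acetic anhydride, CC(=O)OC(C)=O
Why: DMAP-catalysed acylation puts on the hindered tertiary (C10) acetate early, where forcing conditions harm nothing.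

Step 5
Reactants: 7 1,1-diethoxy-3-methylbut-2-ene
Product: 8 (E)-4,4-diethoxy-2-methylbut-2-en-1-ol
Conditions: SeO2 (0.5 eq), t-BuOOH (2 eq, anhydrous), CH2Cl2, 0 °C → rt
Reagents that add atoms: selenium dioxide, O=[Se]=O (oxygen carrier); tert-butyl hydroperoxide, CC(C)(C)OO (terminal oxidant)
Why: Riley allylic oxidation (ene reaction then [2,3]-shift) oxidises only the E-methyl, fixing the alkene geometry that later gives the trans-epoxide.

Step 6
Reactants: 8 (E)-allylic alcohol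
Product: 9 (E)-4,4-diethoxy-2-methylbut-2-en-1-yl acetate
Conditions: Ac2O, pyridine, DMAP (cat.), CH2Cl2, 0 °C
Reagents that add atoms: acetic anhydride, CC(=O)OC(C)=O
Why: Simple acetylation; the primary acetate at C3 is the group the lipase later removes.

Step 7
Reactants: 9 (E)-acetal acetate
Product: 10 (E)-2-methyl-4-oxobut-2-en-1-yl acetate (fragment E)
Conditions: wet SiO2, oxalic acid (cat.), CH2Cl2, rt
Reagents that add atoms: water, O
Why: Mild acid-catalysed acetal hydrolysis liberates the enal without cleaving the allylic acetate or isomerising the E-alkene.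

Step 8
Reactants: 11 benzyl 2-(diethoxyphosphoryl)acetate; 12 paraformaldehyde
Product: 13 benzyl 2-(diethoxyphosphoryl)-3-hydroxypropanoate (racemic)
Conditions: (CH2O)n (1.0 eq), piperidine (10 mol %), THF, 50 °C
Reagents that add atoms: none
Why: Amine-catalysed aldol-type hydroxymethylation of the phosphonoacetate, where the weakly basic medium protonates the adduct before phosphate elimination can occur.

Step 9
Reactants: 13 hydroxymethyl phosphonate
Product: 14 benzyl 3-[(tert-butyldiphenylsilyl)oxy]-2-(diethoxyphosphoryl)propanoate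
Conditions: TBDPSCl, imidazole, DMF, rt
Reagents that add atoms: tert-butyldiphenylsilyl chloride, CC(C)(C)[Si](Cl)(c1ccccc1)c1ccccc1
Why: Silylation gives a robust C13-O group that is a poor leaving group β to the phosphonate carbanion.

Step 10
Reactants: 14 benzyl ester
Product: 15 3-[(tert-butyldiphenylsilyl)oxy]-2-(diethoxyphosphoryl)propanoic acid (fragment P)
Conditions: H2 (1 atm), Pd/C, EtOAc, rt
Reagents that add atoms: none
Why: Neutral hydrogenolysis of the benzyl ester frees the acid without touching the silyl ether or phosphonate.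

Step 11
Reactants: 6 fragment W alkyne; 10 fragment E enal
Product: 17 (2E,4R,8R)-9-[(tert-butyldimethylsilyl)oxy]-4-hydroxy-2,8-dimethylnon-2-en-5-yne-1,8-diyl diacetate, via methylzinc acetylide 16 (not isolated)
Conditions: Me2Zn (3 eq), (S,S)-ProPhenol (20 mol %), Ph3PO (40 mol %), toluene, 0 °C; 6 used in excess (2 eq) and recovered
Reagents that add atoms: none
Why: Trost Zn–ProPhenol catalytic asymmetric alkynylation, in which the dinuclear zinc catalyst delivers the alkynyl group to the Si face of the enal to set C6 (R here, the target sense) by catalyst control with C10 remote.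

Step 12
Reactants: 17 C6 propargylic/allylic alcohol
Product: 18 (2R,3R,4S,8R)-9-[(tert-butyldimethylsilyl)oxy]-2,3-epoxy-4-hydroxy-2,8-dimethylnon-5-yne-1,8-diyl diacetate
Conditions: mCPBA, NaHCO3, CH2Cl2, 0 °C
Reagents that add atoms: 3-chloroperoxybenzoic acid, OOC(=O)c1cccc(Cl)c1
Why: Henbest hydroxyl-directed epoxidation, where A(1,3) strain from the C15 methyl cis to C6 puts C6–H in the alkene plane so the hydrogen-bonded peracid attacks the OH face and gives the threo (4R,5R) epoxy alcohol.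

Step 13
Reactants: 18 epoxy alcohol; 15 fragment P acid
Product: 19 C6 ester of 18 with acid 15 (1:1 epimers at the phosphonate carbon)
Conditions: DCC, DMAP (cat.), CH2Cl2, 0 °C → rt
Reagents that add atoms: none
Why: Steglich esterification acylates the only free hydroxyl (C6) under near-neutral conditions.

Step 14
Reactants: 19 alkynyl phosphonoacetate
Product: 20 C7/C8 1,2-dione of 19
Conditions: RuCl3·xH2O (5 mol %), NaIO4 (3 eq), NaHCO3, CCl4/MeCN/H2O, 0 °C
Reagents that add atoms: sodium periodate, [Na+].[O-]I(=O)(=O)=O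
Why: RuO4 (generated catalytically) oxidises the internal alkyne to the 1,2-diketone, and no C=C bond is present to compete.

Step 15
Reactants: 20 dione phosphonate
Product: 21 butenolide ketone (C7=C11 closed, C8 ketone)
Conditions: LiCl (5 eq), i-Pr2NEt (3 eq), MeCN, 0 °C → rt
Reagents that add atoms: none
Why: Intramolecular Horner–Wadsworth–Emmons olefination under Masamune–Roush conditions closes the five-membered lactone onto the adjacent C7 carbonyl and erases the racemic phosphonate stereocentre.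

Step 16
Reactants: 21 butenolide ketone
Product: 22 C8 alcohol (8S)
Conditions: (R)-Me-CBS oxazaborolidine (0.3 eq), catecholborane (1.5 eq), toluene, −78 °C
Reagents that add atoms: none
Why: Corey–Bakshi–Shibata reduction, with the butenolide alkenyl group as the large substituent, delivers hydride to the face that gives the 8S carbinol by catalyst control.

Step 17
Reactants: 22 C8 alcohol
Product: 23 triacetate (C3 primary, C8 secondary, C10 tertiary acetates)
Conditions: Ac2O, pyridine, DMAP (cat.), CH2Cl2, 0 °C → rt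
Reagents that add atoms: acetic anhydride, CC(=O)OC(C)=O
Why: Acetylation installs the C8 acetate of the target.

Step 18
Reactants: 23 triacetate
Product: 24 C3 primary alcohol (C8 and C10 acetates intact)
Conditions: lipase (immobilised Candida antarctica lipase B), n-BuOH (5 eq), MTBE, 30 °C
Reagents that add atoms: none
Why: Lipase-catalysed transesterification (a serine hydrolase) accepts only the primary acetate, sparing the secondary and tertiary acetates, the lactone and the base-sensitive C6–H/epoxide array that chemical methanolysis would attack.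

Step 19
Reactants: 24 C3 alcohol
Product: 25 C3 epoxy aldehyde
Conditions: Dess–Martin periodinane, NaHCO3, CH2Cl2, 0 °C → rt
Reagents that add atoms: none
Why: Dess–Martin oxidation gives a non-enolisable α-quaternary epoxy aldehyde under buffered neutral conditions.

Step 20
Reactants: 25 epoxy aldehyde
Product: 26 (E)-vinyl iodide (C2=C3)
Conditions: CrCl2 (6 eq), CHI3 (2 eq), THF/dioxane, 0 °C → rt
Reagents that add atoms: iodoform, IC(I)I
Why: Takai olefination adds C2 as an E-configured iodoalkene under non-basic conditions tolerated by the butenolide, epoxide and acetates.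

Step 21
Reactants: 26 vinyl iodide
Product: 27 C1 primary alcohol
Conditions: HF·pyridine, pyridine, THF, 0 °C → rt; used at once
Reagents that add atoms: none
Why: Buffered fluoride desilylation cleaves the primary TBS ether much faster than the TBDPS ether at C13.

Step 22
Reactants: 27 C1 alcohol
Product: 28 C1 aldehyde
Conditions: Dess–Martin periodinane, NaHCO3, CH2Cl2, 0 °C
Reagents that add atoms: none
Why: Dess–Martin oxidation gives the α-acetoxy α-quaternary aldehyde, which cannot epimerise.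

Step 23
Reactants: 28 iodo aldehyde
Product: 30 macrocyclic allylic alcohol (C1 epimers), via alkenylchromium dichloride 29 (not isolated)
Conditions: CrCl2 (10 eq), NiCl2 (2 mol %), DMSO/THF, rt, syringe-pump addition to 2 mM
Reagents that add atoms: none
Why: Intramolecular Nozaki–Hiyama–Kishi reaction closes the ten-membered ring chemoselectively at the aldehyde under neutral conditions, and the new C1 carbinol configuration is irrelevant because it is oxidised next.

Step 24
Reactants: 30 macrocyclic allylic alcohol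
Product: 31 macrocyclic (E)-enone
Conditions: Dess–Martin periodinane, NaHCO3, CH2Cl2, 0 °C → rt
Reagents that add atoms: none
Why: Dess–Martin oxidation converges both C1 epimers on the C1 ketone before the alkene is saturated, so a free C1–OH never faces the epoxide transannularly.

Step 25
Reactants: 31 enone
Product: 32 saturated C1 ketone (C13 TBDPS ether)
Conditions: 2-nitrobenzenesulfonylhydrazide, Et3N, CH2Cl2, rt
Reagents that add atoms: none
Why: Diimide reduction transfers H2 concertedly to the disubstituted C2=C3 bond, leaving the tetrasubstituted butenolide alkene and (no metal present) the epoxide untouched.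

Step 26
Reactants: 32 silyl ether
Product: 33 (4R,5R,6S,8S,10R)-8,10-diacetoxy-4,5-epoxy-13-hydroxy-1-oxogermacr-7(11)-en-12,6-olide (target)
Conditions: TBAF, AcOH (1:1), THF, 0 °C → rt
Reagents that add atoms: none
Why: Acetic-acid-buffered fluoride desilylation frees the C13 alcohol at near-neutral pH, preserving the acetates and the base- and acid-sensitive C6–H/epoxide/ketone array.

## Compound list

1 | 2-methylprop-2-en-1-ol | CC(=C)CO | starting material
2 | (S)-(2-methyloxiran-2-yl)methanol | C[C@]1(CO)CO1 | intermediate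
3 | (R)-tert-butyldimethyl[(2-methyloxiran-2-yl)methoxy]silane | C[C@]1(CO[Si](C)(C)C(C)(C)C)CO1 | intermediate
4 | lithium acetylide–ethylenediamine complex | [Li+].[C-]#C.NCCN | starting material
5 | (R)-1-[(tert-butyldimethylsilyl)oxy]-2-methylpent-4-yn-2-ol | C[C@](O)(CO[Si](C)(C)C(C)(C)C)CC#C | intermediate
6 | (R)-1-[(tert-butyldimethylsilyl)oxy]-2-methylpent-4-yn-2-yl acetate (fragment W) | C[C@](OC(C)=O)(CO[Si](C)(C)C(C)(C)C)CC#C | intermediate
7 | 1,1-diethoxy-3-methylbut-2-ene | CCOC(OCC)C=C(C)C | starting material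
8 | (E)-4,4-diethoxy-2-methylbut-2-en-1-ol | CCOC(OCC)/C=C(\C)CO | intermediate
9 | (E)-4,4-diethoxy-2-methylbut-2-en-1-yl acetate | CCOC(OCC)/C=C(\C)COC(C)=O | intermediate
10 | (E)-2-methyl-4-oxobut-2-en-1-yl acetate (fragment E) | CC(=O)OC/C(C)=C/C=O | intermediate
11 | benzyl 2-(diethoxyphosphoryl)acetate | CCOP(=O)(OCC)CC(=O)OCc1ccccc1 | starting material
12 | paraformaldehyde (formaldehyde) | C=O | starting material
13 | benzyl 2-(diethoxyphosphoryl)-3-hydroxypropanoate (racemic) | CCOP(=O)(OCC)C(CO)C(=O)OCc1ccccc1 | intermediate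
14 | benzyl 3-[(tert-butyldiphenylsilyl)oxy]-2-(diethoxyphosphoryl)propanoate (racemic) | CCOP(=O)(OCC)C(CO[Si](c1ccccc1)(c1ccccc1)C(C)(C)C)C(=O)OCc1ccccc1 | intermediate
15 | 3-[(tert-butyldiphenylsilyl)oxy]-2-(diethoxyphosphoryl)propanoic acid (racemic; fragment P) | CCOP(=O)(OCC)C(CO[Si](c1ccccc1)(c1ccccc1)C(C)(C)C)C(O)=O | intermediate
16 | methylzinc acetylide of 6 | C[Zn]C#CC[C@@](C)(OC(C)=O)CO[Si](C)(C)C(C)(C)C | intermediate
17 | (2E,4R,8R)-9-[(tert-butyldimethylsilyl)oxy]-4-hydroxy-2,8-dimethylnon-2-en-5-yne-1,8-diyl diacetate | CC(=O)OC/C(C)=C/[C@@H](O)C#CC[C@@](C)(OC(C)=O)CO[Si](C)(C)C(C)(C)C | intermediate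
18 | (2R,3R,4S,8R)-9-[(tert-butyldimethylsilyl)oxy]-2,3-epoxy-4-hydroxy-2,8-dimethylnon-5-yne-1,8-diyl diacetate | CC(=O)OC[C@@]1(C)O[C@@H]1[C@@H](O)C#CC[C@@](C)(OC(C)=O)CO[Si](C)(C)C(C)(C)C | intermediate
19 | (2R,3R,4S,8R)-1,8-diacetoxy-9-[(tert-butyldimethylsilyl)oxy]-2,3-epoxy-2,8-dimethylnon-5-yn-4-yl 3-[(tert-butyldiphenylsilyl)oxy]-2-(diethoxyphosphoryl)propanoate (epimers at the phosphonate carbon) | CC(=O)OC[C@@]1(C)O[C@@H]1[C@@H](OC(=O)C(CO[Si](c2ccccc2)(c2ccccc2)C(C)(C)C)P(=O)(OCC)OCC)C#CC[C@@](C)(OC(C)=O)CO[Si](C)(C)C(C)(C)C | intermediate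
20 | (2R,3R,4R,8R)-1,8-diacetoxy-9-[(tert-butyldimethylsilyl)oxy]-2,3-epoxy-2,8-dimethyl-5,6-dioxononan-4-yl 3-[(tert-butyldiphenylsilyl)oxy]-2-(diethoxyphosphoryl)propanoate | CC(=O)OC[C@@]1(C)O[C@@H]1[C@@H](OC(=O)C(CO[Si](c2ccccc2)(c2ccccc2)C(C)(C)C)P(=O)(OCC)OCC)C(=O)C(=O)C[C@@](C)(OC(C)=O)CO[Si](C)(C)C(C)(C)C | intermediate
21 | (S)-5-[(2R,3R)-3-(acetoxymethyl)-3-methyloxiran-2-yl]-4-[(R)-3-acetoxy-4-[(tert-butyldimethylsilyl)oxy]-3-methylbutanoyl]-3-{[(tert-butyldiphenylsilyl)oxy]methyl}furan-2(5H)-one | CC(=O)OC[C@@]1(C)O[C@@H]1[C@H]2OC(=O)C(CO[Si](c3ccccc3)(c3ccccc3)C(C)(C)C)=C2C(=O)C[C@@](C)(OC(C)=O)CO[Si](C)(C)C(C)(C)C | intermediate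
22 | (S)-5-[(2R,3R)-3-(acetoxymethyl)-3-methyloxiran-2-yl]-4-[(1S,3R)-3-acetoxy-4-[(tert-butyldimethylsilyl)oxy]-1-hydroxy-3-methylbutyl]-3-{[(tert-butyldiphenylsilyl)oxy]methyl}furan-2(5H)-one | CC(=O)OC[C@@]1(C)O[C@@H]1[C@H]2OC(=O)C(CO[Si](c3ccccc3)(c3ccccc3)C(C)(C)C)=C2[C@@H](O)C[C@@](C)(OC(C)=O)CO[Si](C)(C)C(C)(C)C | intermediate
23 | (S)-5-[(2R,3R)-3-(acetoxymethyl)-3-methyloxiran-2-yl]-4-[(1S,3R)-1,3-diacetoxy-4-[(tert-butyldimethylsilyl)oxy]-3-methylbutyl]-3-{[(tert-butyldiphenylsilyl)oxy]methyl}furan-2(5H)-one | CC(=O)OC[C@@]1(C)O[C@@H]1[C@H]2OC(=O)C(CO[Si](c3ccccc3)(c3ccccc3)C(C)(C)C)=C2[C@@H](OC(C)=O)C[C@@](C)(OC(C)=O)CO[Si](C)(C)C(C)(C)C | intermediate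
24 | (S)-4-[(1S,3R)-1,3-diacetoxy-4-[(tert-butyldimethylsilyl)oxy]-3-methylbutyl]-3-{[(tert-butyldiphenylsilyl)oxy]methyl}-5-[(2R,3R)-3-(hydroxymethyl)-3-methyloxiran-2-yl]furan-2(5H)-one | OC[C@@]1(C)O[C@@H]1[C@H]2OC(=O)C(CO[Si](c3ccccc3)(c3ccccc3)C(C)(C)C)=C2[C@@H](OC(C)=O)C[C@@](C)(OC(C)=O)CO[Si](C)(C)C(C)(C)C | intermediate
25 | (S)-4-[(1S,3R)-1,3-diacetoxy-4-[(tert-butyldimethylsilyl)oxy]-3-methylbutyl]-3-{[(tert-butyldiphenylsilyl)oxy]methyl}-5-[(2R,3S)-3-formyl-3-methyloxiran-2-yl]furan-2(5H)-one | O=C[C@@]1(C)O[C@@H]1[C@H]2OC(=O)C(CO[Si](c3ccccc3)(c3ccccc3)C(C)(C)C)=C2[C@@H](OC(C)=O)C[C@@](C)(OC(C)=O)CO[Si](C)(C)C(C)(C)C | intermediate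
26 | (S)-4-[(1S,3R)-1,3-diacetoxy-4-[(tert-butyldimethylsilyl)oxy]-3-methylbutyl]-3-{[(tert-butyldiphenylsilyl)oxy]methyl}-5-[(2R,3R)-3-[(E)-2-iodoethenyl]-3-methyloxiran-2-yl]furan-2(5H)-one | I/C=C/[C@@]1(C)O[C@@H]1[C@H]2OC(=O)C(CO[Si](c3ccccc3)(c3ccccc3)C(C)(C)C)=C2[C@@H](OC(C)=O)C[C@@](C)(OC(C)=O)CO[Si](C)(C)C(C)(C)C | intermediate
27 | (S)-4-[(1S,3R)-1,3-diacetoxy-4-hydroxy-3-methylbutyl]-3-{[(tert-butyldiphenylsilyl)oxy]methyl}-5-[(2R,3R)-3-[(E)-2-iodoethenyl]-3-methyloxiran-2-yl]furan-2(5H)-one | I/C=C/[C@@]1(C)O[C@@H]1[C@H]2OC(=O)C(CO[Si](c3ccccc3)(c3ccccc3)C(C)(C)C)=C2[C@@H](OC(C)=O)C[C@@](C)(OC(C)=O)CO | intermediate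
28 | (S)-4-[(1S,3R)-1,3-diacetoxy-3-methyl-4-oxobutyl]-3-{[(tert-butyldiphenylsilyl)oxy]methyl}-5-[(2R,3R)-3-[(E)-2-iodoethenyl]-3-methyloxiran-2-yl]furan-2(5H)-one | I/C=C/[C@@]1(C)O[C@@H]1[C@H]2OC(=O)C(CO[Si](c3ccccc3)(c3ccccc3)C(C)(C)C)=C2[C@@H](OC(C)=O)C[C@@](C)(OC(C)=O)C=O | intermediate
29 | alkenylchromium dichloride from 28 (C2–CrCl2) | Cl[Cr](Cl)/C=C/[C@@]1(C)O[C@@H]1[C@H]2OC(=O)C(CO[Si](c3ccccc3)(c3ccccc3)C(C)(C)C)=C2[C@@H](OC(C)=O)C[C@@](C)(OC(C)=O)C=O | intermediate
30 | (2E,4R,5R,6S,8S,10R)-8,10-diacetoxy-13-[(tert-butyldiphenylsilyl)oxy]-4,5-epoxy-1-hydroxygermacra-2,7(11)-dien-12,6-olide (C1 epimers) | CC(=O)O[C@H]1C[C@@](C)(OC(C)=O)C(O)/C=C/[C@@]2(C)O[C@@H]2[C@H]2OC(=O)C(CO[Si](c3ccccc3)(c3ccccc3)C(C)(C)C)=C12 | intermediate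
31 | (2E,4R,5R,6S,8S,10R)-8,10-diacetoxy-13-[(tert-butyldiphenylsilyl)oxy]-4,5-epoxy-1-oxogermacra-2,7(11)-dien-12,6-olide | CC(=O)O[C@H]1C[C@@](C)(OC(C)=O)C(=O)/C=C/[C@@]2(C)O[C@@H]2[C@H]2OC(=O)C(CO[Si](c3ccccc3)(c3ccccc3)C(C)(C)C)=C12 | intermediate
32 | (4R,5R,6S,8S,10R)-8,10-diacetoxy-13-[(tert-butyldiphenylsilyl)oxy]-4,5-epoxy-1-oxogermacr-7(11)-en-12,6-olide | CC(=O)O[C@H]1C[C@@](C)(OC(C)=O)C(=O)CC[C@@]2(C)O[C@@H]2[C@H]2OC(=O)C(CO[Si](c3ccccc3)(c3ccccc3)C(C)(C)C)=C12 | intermediate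
33 | (4R,5R,6S,8S,10R)-8,10-diacetoxy-4,5-epoxy-13-hydroxy-1-oxogermacr-7(11)-en-12,6-olide | CC(=O)O[C@H]1C[C@@](C)(OC(C)=O)C(=O)CC[C@@]2(C)O[C@@H]2[C@H]2OC(=O)C(CO)=C12 | target

## Step count and risks

Total steps: 26. Longest linear sequence: 20 steps (steps 1–4, then 11–26).

The three steps most likely to fail:

Step 15 (butenolide closure). The carbanion carries a β-silyloxy group that could be expelled, the C8 carbonyl could compete with C7 to give a six-membered ring, and the base could eliminate the C10 acetate or open the epoxide from C6. The fallback sets out from 18 and replaces the phosphonate anion by a neutral, ester-stabilised phosphorus ylide. Acrylic acid is converted with NBS in water into 2-bromo-3-hydroxypropanoic acid F1, which is silylated (TBDPSCl, imidazole; aqueous K2CO3 work-up to cleave the silyl ester) to 2-bromo-3-[(tert-butyldiphenylsilyl)oxy]propanoic acid F2. DCC/DMAP coupling of F2 with 18 gives the α-bromo ester F3, and RuCl3/NaIO4 oxidises its alkyne to the bromo dione F4. PPh3 (MeCN, 40 °C) then gives the phosphonium bromide F5, and Et3N triggers an intramolecular Wittig olefination onto C7 that comes back to the route at 21.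

Step 16 (CBS reduction at C8). The ketone sits between a bulky tetrasubstituted butenolide and a neopentyl-type chain, so catalyst control may be eroded by substrate bias. The fallback sets out from 21 and corrects the configuration by inversion instead of setting it by reduction. Luche reduction (NaBH4, CeCl3·7H2O, MeOH, −78 °C) gives the C8 alcohols under substrate control; any 8S alcohol is 22 itself. The (8R)-alcohol F6 is treated with acetic acid under Mitsunobu conditions (PPh3, DIAD, THF), which installs the acetate with inversion and comes back to the route at 23.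

Step 23 (NHK closure of the ten-membered ring). A strained ring holding an E-alkene, a trans-epoxide and the butenolide sp2 carbon must close against oligomerisation. The fallback sets out from 26 and closes the same C2=C3 region by ring-closing metathesis. Bu3SnH (Et3B, air, toluene, 0 °C) exchanges iodine for hydrogen to give the terminal vinyl epoxide F7. HF·pyridine gives the C1 alcohol F8 and Dess–Martin oxidation the C1 aldehyde F9. Intermolecular Nozaki–Hiyama–Kishi addition of vinyl bromide (CrCl2, NiCl2 cat., DMSO) gives the C1 vinyl carbinol F10. Metathesis with (H2IMes)(PCy3)Cl2Ru=CHPh (second-generation Grubbs catalyst; CH2Cl2, 40 °C, 1 mM) then gives 30 and/or its C2=C3 Z isomer F11. F11 is carried through the conditions of steps 24 and 25, via the Z-enone F12, so the fallback comes back to the route at 30 or, for the Z series, at 32.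

## Further compounds

F1 | step 15 | 2-bromo-3-hydroxypropanoic acid (racemic) | OCC(Br)C(O)=O
F2 | step 15 | 2-bromo-3-[(tert-butyldiphenylsilyl)oxy]propanoic acid (racemic) | OC(=O)C(Br)CO[Si](c1ccccc1)(c1ccccc1)C(C)(C)C
F3 | step 15 | C6 α-bromo ester of 18 with F2 | CC(=O)OC[C@@]1(C)O[C@@H]1[C@@H](OC(=O)C(Br)CO[Si](c2ccccc2)(c2ccccc2)C(C)(C)C)C#CC[C@@](C)(OC(C)=O)CO[Si](C)(C)C(C)(C)C
F4 | step 15 | C7/C8 1,2-dione of F3 | CC(=O)OC[C@@]1(C)O[C@@H]1[C@@H](OC(=O)C(Br)CO[Si](c2ccccc2)(c2ccccc2)C(C)(C)C)C(=O)C(=O)C[C@@](C)(OC(C)=O)CO[Si](C)(C)C(C)(C)C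
F5 | step 15 | triphenylphosphonium bromide from F4 | CC(=O)OC[C@@]1(C)O[C@@H]1[C@@H](OC(=O)C(CO[Si](c2ccccc2)(c2ccccc2)C(C)(C)C)[P+](c2ccccc2)(c2ccccc2)c2ccccc2)C(=O)C(=O)C[C@@](C)(OC(C)=O)CO[Si](C)(C)C(C)(C)C.[Br-]
F6 | step 16 | (8R)-epimer of alcohol 22 | CC(=O)OC[C@@]1(C)O[C@@H]1[C@H]2OC(=O)C(CO[Si](c3ccccc3)(c3ccccc3)C(C)(C)C)=C2[C@H](O)C[C@@](C)(OC(C)=O)CO[Si](C)(C)C(C)(C)C
F7 | step 23 | terminal vinyl epoxide (26 with I replaced by H) | C=C[C@@]1(C)O[C@@H]1[C@H]2OC(=O)C(CO[Si](c3ccccc3)(c3ccccc3)C(C)(C)C)=C2[C@@H](OC(C)=O)C[C@@](C)(OC(C)=O)CO[Si](C)(C)C(C)(C)C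
F8 | step 23 | C1 alcohol of F7 | C=C[C@@]1(C)O[C@@H]1[C@H]2OC(=O)C(CO[Si](c3ccccc3)(c3ccccc3)C(C)(C)C)=C2[C@@H](OC(C)=O)C[C@@](C)(OC(C)=O)CO
F9 | step 23 | C1 aldehyde of F7 | C=C[C@@]1(C)O[C@@H]1[C@H]2OC(=O)C(CO[Si](c3ccccc3)(c3ccccc3)C(C)(C)C)=C2[C@@H](OC(C)=O)C[C@@](C)(OC(C)=O)C=O
F10 | step 23 | C1 vinyl carbinol (C1 epimers) | C=C[C@@]1(C)O[C@@H]1[C@H]2OC(=O)C(CO[Si](c3ccccc3)(c3ccccc3)C(C)(C)C)=C2[C@@H](OC(C)=O)C[C@@](C)(OC(C)=O)C(O)C=C
F11 | step 23 | (2Z)-isomer of macrocyclic alcohol 30 | CC(=O)O[C@H]1C[C@@](C)(OC(C)=O)C(O)/C=C\[C@@]2(C)O[C@@H]2[C@H]2OC(=O)C(CO[Si](c3ccccc3)(c3ccccc3)C(C)(C)C)=C12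
F12 | step 23 | (2Z)-isomer of enone 31 | CC(=O)O[C@H]1C[C@@](C)(OC(C)=O)C(=O)/C=C\[C@@]2(C)O[C@@H]2[C@H]2OC(=O)C(CO[Si](c3ccccc3)(c3ccccc3)C(C)(C)C)=C12
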